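The readings stem from a simulated flask for substances that don't exist; noise was put on by code.

1. In a one-step world, Q + L -> J + Z, this flask stops with 20.0% of the Q charge left: the floor, one minus L charged over Q charged, with L as limiting reagent.

common to all: Q 0.50 mM

|  | L | remark | time |
|---|---|---|---|
| birch | 0.40 mM | the very flask that is asked about, followed so far |  |
| flask | 0.400 mM |  | 8.0 min |

birch run (percent of the Q charged)

| time / s | Q / % | J / % |
|---|---|---|
| 10.0 | 54.5 | 24.1 |
| 20.0 | 43.5 | 17.3 |
| 30.0 | 37.7 | 11.3 |
| 50.0 | 32.0 | 4.3 |
| 80.0 | 28.5 | 0.9 |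
| 90.0 | 29.6 | 0.5 |

(each reading ± 1 percentage point)

- percent here means Q units held: one D counts as two
- what is said of G includes D and E
- E is a solid; its amount is given per volume of the solution
- what was read earlier has a scatter of 1 percentage point, one standard deviation
- candidate steps: L + J -> G + Z; Q + L -> J + Z; E <-> G; J -> X; Q + G <-> D
- in an amount of G, one D counts as one G

1. amount of Q at 8.0 min, in percent of the Q charged
2. amount of J at 8.0 min, in percent of the Q charged
3. amount of G at 8.0 min, in percent of the Q charged

2. The real flask has a second use for L, because L + J -> G + Z takes another L per G, and each D holds one Q. So once L is at zero, I reckon Q = floor + G − D/2, all as fractions of the Q charge, with D in Q units held, where one D counts as two.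

3. Fastest rung: Q reads 54.5% by 10.0 s, about half the charge.

4. Next rung: J falls from 17.3% to 4.3% between 20.0 s and 50.0 s, a read half-life of 14.9 s, longer than that first drop.

5. Next rung: Q stands flat, 28.5% and then 29.6%, each with a scatter of 1 percentage point. Their mean, 29.1%, lies above the floor. I read the flat Q as L near zero.

6. Last rung: the asked 8.0 min is 32.2 read half-lives of J. I commit to J at 0%, Q near 29.1%, and, guessing D small, G near 9.05%.

7. The forecast gives Q 30%, J 0%, G 14%, holding that “total G (G+D+E) stays about 14”. Its G is higher than mine; by the floor rule, its figures ask for D near 8.00% in Q units held.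

The flask gives Q 28.0%, J 0%, G 8.17% at 8.0 min, with D at 0.241% and L at 0%.

    L + J → G + Z (k = 93.0 M⁻¹ s⁻¹)
    Q + L → J + Z (k = 221 M⁻¹ s⁻¹)
    E ⇌ G, rate k3*(cs3 - [G]) while solid is left; crystals form when [G] > cs3 (solubility = 0.00500 mM, k = 0.376 s⁻¹)
    J → X (k = 0.0768 s⁻¹)
    Q + G ⇌ D, settled at all times (K = 860 M⁻¹)

On this flask, floor plus G minus D/2 makes 28.0%. The neighbour flask with 0.10 mM of L has a floor of 80.0%, and with its G of 0.501% and D of 0.257% the rule makes 80.4%; that flask holds Q at 80.4%.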